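**Retrosynthetic overview**
- The C4–C5 epoxide is installed last, by hydroxyl-directed epoxidation of the (4Z)-allylic alcohol in the finished ten-membered ring.
- The ten-membered ring is closed at C6–C7 by an acid-catalysed intramolecular allylboration of a (Z)-enal by an allyl-Bpin built into a preformed butenolide; this sets C6 and C7 and unveils the α-methylene lactone.
- The butenolide (8,12-lactone) comes from an aldehyde by (R)-proline α-aminoxylation (sets C8, the first stereocentre), Z-selective olefination and lactonisation.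
- The acyclic chain comes from a B-alkyl Suzuki coupling of a (Z)-vinyl iodide (carbomagnesiation of propargyl alcohol, tiglate put on early) with a (Z)-dienol-derived borane.
- Ring order: butenolide, then carbocycle, then epoxide.

Assumption: locants C1–C15 follow germacrane numbering (C12 lactone carbonyl, C13 exocyclic methylene, C14 the CH2O carbon, C15 the methyl); tiglate means (2E)-2-methylbut-2-enoate and Bpin means 4,4,5,5-tetramethyl-1,3,2-dioxaborolan-2-yl.

**Step 1**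
Reactants: 1 prop-2-yn-1-ol; 2 2-(2-bromoethyl)-1,3-dioxolane
Product: 5 (2Z)-2-[2-(1,3-dioxolan-2-yl)ethyl]-3-iodoprop-2-en-1-ol, via Grignard reagent 3 (not isolated), via vinylmagnesium alkoxide 4 (not isolated)
Conditions: 2 (3 equiv), Mg turnings, THF, 25–30 °C; then 1, CuI (10 mol%), −10 °C to rt; then I2, −40 to 0 °C; aq. NH4Cl/Na2S2O3
Reagents that add atoms: iodine, [I][I]
Why: Copper-catalysed anti-carbomagnesiation of a propargylic alcohol puts the alkyl group on the internal carbon and magnesium on the terminal carbon, held cis to the alkoxide in a five-membered chelate, so iodinolysis gives only the Z iodide, with the future C2 site cis to the C14 arm.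

**Step 2**
Reactants: 5 (2Z)-2-[2-(1,3-dioxolan-2-yl)ethyl]-3-iodoprop-2-en-1-ol
Product: 6 (2Z)-2-[2-(1,3-dioxolan-2-yl)ethyl]-3-iodoprop-2-en-1-yl tiglate
Conditions: tiglic acid (1.2 equiv), N,N'-dicyclohexylcarbodiimide, DMAP (10 mol%), CH2Cl2, 0 °C to rt
Reagents that add atoms: tiglic acid, C/C=C(\C)C(=O)O
Why: Steglich esterification of the primary allylic alcohol keeps the E geometry of the acid and leaves the vinyl iodide and acetal untouched.

**Step 3**
Reactants: 7 (2Z)-3-methylpent-2-en-4-yn-1-ol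
Product: 8 (2Z)-3-methylpenta-2,4-dien-1-ol
Conditions: H2 (1 atm), 5% Pd/CaCO3 poisoned with Pb(OAc)2, quinoline, EtOAc, 0 °C, stopped after 1 equiv H2
Reagents that add atoms: none
Why: Lindlar-type semihydrogenation stops at the terminal vinyl group and does not touch the Z trisubstituted alkene.

**Step 4**
Reactants: 8 (2Z)-3-methylpenta-2,4-dien-1-ol; 6 (2Z)-2-[2-(1,3-dioxolan-2-yl)ethyl]-3-iodoprop-2-en-1-yl tiglate
Product: 10 (2Z,6Z)-2-[2-(1,3-dioxolan-2-yl)ethyl]-8-hydroxy-6-methylocta-2,6-dien-1-yl tiglate, via bis(9-BBN) adduct 9 (not isolated)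
Conditions: 8 (1.3 equiv), 9-BBN dimer (2.9 equiv B–H), THF, 0 °C to rt; then 6, PdCl2(dppf) (5 mol%), AsPh3 (10 mol%), Cs2CO3, DMF/H2O, rt
Reagents that add atoms: none
Why: 9-BBN hydroborates only the monosubstituted diene terminus (anti-Markovnikov, the hydroxyl being masked in situ as its borinate), and the B-alkyl Suzuki–Miyaura coupling with the vinyl iodide goes with retention, so C2 ends cis to C14.

**Step 5**
Reactants: 10 (2Z,6Z)-2-[2-(1,3-dioxolan-2-yl)ethyl]-8-hydroxy-6-methylocta-2,6-dien-1-yl tiglate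
Product: 11 (2Z,6Z)-8-hydroxy-6-methyl-2-(3-oxopropyl)octa-2,6-dien-1-yl tiglate
Conditions: PPTS (0.3 equiv), acetone/H2O 9:1, 50 °C
Reagents that add atoms: water, O
Why: Mild acid-catalysed acetal hydrolysis (transacetalisation) unmasks the C7 aldehyde without affecting the allylic ester, the allylic alcohol or the alkenes.

**Step 6**
Reactants: 12 ethyl 2-(diphenoxyphosphoryl)acetate
Product: 13 ethyl 2-(diphenoxyphosphoryl)-3-(Bpin)propanoate
Conditions: NaH (1.0 equiv), THF, 0 °C; then 2-(iodomethyl)-Bpin (1.0 equiv), 0 °C to rt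
Reagents that add atoms: 2-(iodomethyl)-4,4,5,5-tetramethyl-1,3,2-dioxaborolane, ICB1OC(C)(C)C(C)(C)O1
Why: SN2 alkylation at carbon of the sodium phosphonoacetate by the boron-activated primary iodide gives an Ando-type reagent; its acidic α-carbon is racemic and is planarised again in step 7, so it carries no stereochemical information.

**Step 7**
Reactants: 11 (2Z,6Z)-8-hydroxy-6-methyl-2-(3-oxopropyl)octa-2,6-dien-1-yl tiglate; 13 ethyl 2-(diphenoxyphosphoryl)-3-(Bpin)propanoate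
Product: 15 ethyl (2Z,4S,6Z,10Z)-4-(anilinooxy)-12-hydroxy-10-methyl-6-[(tigloyloxy)methyl]-2-[(Bpin)methyl]dodeca-2,6,10-trienoate, via (S)-alpha-anilinooxy aldehyde 14 (not isolated)
Conditions: nitrosobenzene (1.0 equiv, slow addition), (R)-proline (20 mol%), MeCN, −20 °C; then 13 (1.3 equiv), NaI, DBU, THF, −78 to 0 °C
Reagents that add atoms: nitrosobenzene, O=Nc1ccccc1
Why: Enamine catalysis: the (R)-proline-catalysed α-aminoxylation (O-selective nitroso aldol) delivers oxygen to the enamine face directed by the carboxylic acid hydrogen bond and sets C8 as S (the first stereocentre, typically above 95% ee), and the in-situ Ando-type Z-selective Horner–Wadsworth–Emmons olefination traps the labile aldehyde with the ester cis to C8.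

**Step 8**
Reactants: 15 ethyl (2Z,4S,6Z,10Z)-4-(anilinooxy)-12-hydroxy-10-methyl-6-[(tigloyloxy)methyl]-2-[(Bpin)methyl]dodeca-2,6,10-trienoate
Product: 17 (2Z,6Z)-8-hydroxy-6-methyl-2-({(2S)-5-oxo-4-[(Bpin)methyl]-2,5-dihydrofuran-2-yl}methyl)octa-2,6-dien-1-yl tiglate, via (Z)-gamma-hydroxy enoate 16 (not isolated)
Conditions: Zn dust, AcOH/THF 1:4, 0 °C to rt; then PPTS (cat.), CH2Cl2, rt
Reagents that add atoms: none
Why: Reductive N–O cleavage by zinc in acetic acid frees the C8 hydroxyl, which lactonises at once onto the cis ester (Z-γ-hydroxy enoate to butenolide) without touching C8; no base is used, so the acidic butenolide γ-hydrogen is not epimerised.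

**Step 9**
Reactants: 17 (2Z,6Z)-8-hydroxy-6-methyl-2-({(2S)-5-oxo-4-[(Bpin)methyl]-2,5-dihydrofuran-2-yl}methyl)octa-2,6-dien-1-yl tiglate
Product: 18 (2Z,6Z)-6-methyl-8-oxo-2-({(2S)-5-oxo-4-[(Bpin)methyl]-2,5-dihydrofuran-2-yl}methyl)octa-2,6-dien-1-yl tiglate
Conditions: activated MnO2 (15 equiv), CH2Cl2, 0 °C to rt, dark; used at once
Reagents that add atoms: none
Why: Allylic oxidation with MnO2 converts only the electron-rich allylic alcohol into the (Z)-enal without Z/E isomerisation; the electron-poor 2-carbonyl allylboronate is inert to MnO2 and adds to aldehydes only slowly without acid.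

**Step 10**
Reactants: 18 (2Z,6Z)-6-methyl-8-oxo-2-({(2S)-5-oxo-4-[(Bpin)methyl]-2,5-dihydrofuran-2-yl}methyl)octa-2,6-dien-1-yl tiglate
Product: 20 (1(10)Z,4Z,6R,7S,8S)-6-hydroxy-14-(tigloyloxy)germacra-1(10),4,11(13)-trien-12,8-olide, via macrocyclic pinacol borate 19 (not isolated)
Conditions: (S)-3,3'-bis(2,4,6-triisopropylphenyl)-BINOL N-triflyl phosphoramide (15 mol%), toluene, 4 Å MS, 0 °C to rt, 18 added by syringe pump to 0.001 mol/L; then aq. NaHCO3
Reagents that add atoms: none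
Why: Proposed new method: a Brønsted-acid-catalysed macrocyclising allylboration in which the chiral acid hydrogen-bonds to a pinacol oxygen, boron binds the aldehyde oxygen and the allyl unit transfers through a six-membered chair; the ring-locked E-type allyl fragment (C8 trans to CH2B) with the aldehyde substituent equatorial gives the anti C6/C7 relationship, the bond forms on the butenolide face opposite the C8–C9 bond (trans-fused lactone), the two ring bonds at C6 and C7 come out gauche as a ten-membered ring requires, and the (S)-acid is expected to direct attack to the aldehyde Si face already favoured by the substrate; the closest known reactions are triflic-acid-catalysed allylborations of aldehydes with 2-alkoxycarbonyl allylboronates, chiral-phosphoric-acid-catalysed allylborations with allyl-Bpin, and metal-mediated intramolecular Barbier allylations that close ten-membered germacranolide rings.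

**Step 11**
Reactants: 20 (1(10)Z,4Z,6R,7S,8S)-6-hydroxy-14-(tigloyloxy)germacra-1(10),4,11(13)-trien-12,8-olide
Product: 21 CNP0116446.1, (1(10)Z,4S,5R,6S,7S,8S)-4,5-epoxy-6-hydroxy-14-(tigloyloxy)germacra-1(10),11(13)-dien-12,8-olide
Conditions: VO(acac)2 (5 mol%), t-BuOOH (1.3 equiv, 5.5 mol/L in decane), 2,6-lutidine (0.2 equiv), CH2Cl2, 0 °C
Reagents that add atoms: tert-butyl hydroperoxide, CC(C)(C)OO
Why: In this hydroxyl-directed vanadium-catalysed epoxidation of the allylic alcohol, H6 eclipses the alkene to avoid A(1,3) strain with C3, so the C6 hydroxyl delivers the peroxide to the outer face of the Z C4=C5 bond, anti to C7, giving the threo epoxy alcohol (4S,5R); the electron-poor methylene lactone, the tiglate and the remote C1=C10 alkene are not epoxidised.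

**Compound list**
1 | prop-2-yn-1-ol | C#CCO | starting material
2 | 2-(2-bromoethyl)-1,3-dioxolane | BrCCC1OCCO1 | starting material
3 | [2-(1,3-dioxolan-2-yl)ethyl]magnesium bromide | Br[Mg]CCC1OCCO1 | intermediate
4 | bromomagnesium (2Z)-3-(bromomagnesio)-2-[2-(1,3-dioxolan-2-yl)ethyl]prop-2-en-1-olate | Br[Mg]/C=C(/CCC1OCCO1)CO[Mg]Br | intermediate
5 | (2Z)-2-[2-(1,3-dioxolan-2-yl)ethyl]-3-iodoprop-2-en-1-ol | I/C=C(/CCC1OCCO1)CO | intermediate
6 | (2Z)-2-[2-(1,3-dioxolan-2-yl)ethyl]-3-iodoprop-2-en-1-yl tiglate | I/C=C(/CCC1OCCO1)COC(=O)/C(C)=C/C | intermediate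
7 | (2Z)-3-methylpent-2-en-4-yn-1-ol | C#C/C(C)=C\CO | starting material
8 | (2Z)-3-methylpenta-2,4-dien-1-ol | C=C/C(C)=C\CO | intermediate
9 | 9-[(3Z)-5-(9-borabicyclo[3.3.1]nonan-9-yloxy)-3-methylpent-3-en-1-yl]-9-borabicyclo[3.3.1]nonane | C(CB1C2CCCC1CCC2)/C(C)=C\COB1C2CCCC1CCC2 | intermediate
10 | (2Z,6Z)-2-[2-(1,3-dioxolan-2-yl)ethyl]-8-hydroxy-6-methylocta-2,6-dien-1-yl tiglate | OC/C=C(C)\CC/C=C(/CCC1OCCO1)COC(=O)/C(C)=C/C | intermediate
11 | (2Z,6Z)-8-hydroxy-6-methyl-2-(3-oxopropyl)octa-2,6-dien-1-yl tiglate | OC/C=C(C)\CC/C=C(/CCC=O)COC(=O)/C(C)=C/C | intermediate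
12 | ethyl 2-(diphenoxyphosphoryl)acetate | CCOC(=O)CP(=O)(Oc1ccccc1)Oc1ccccc1 | starting material
13 | ethyl 2-(diphenoxyphosphoryl)-3-(Bpin)propanoate (racemic) | CCOC(=O)C(CB1OC(C)(C)C(C)(C)O1)P(=O)(Oc1ccccc1)Oc1ccccc1 | intermediate
14 | (2Z,6Z)-2-[(2S)-2-(anilinooxy)-3-oxopropyl]-8-hydroxy-6-methylocta-2,6-dien-1-yl tiglate | O=C[C@@H](ONc1ccccc1)C/C(COC(=O)/C(C)=C/C)=C/CC/C(C)=C\CO | intermediate
15 | ethyl (2Z,4S,6Z,10Z)-4-(anilinooxy)-12-hydroxy-10-methyl-6-[(tigloyloxy)methyl]-2-[(Bpin)methyl]dodeca-2,6,10-trienoate | CCOC(=O)/C(CB1OC(C)(C)C(C)(C)O1)=C\[C@@H](ONc1ccccc1)C/C(COC(=O)/C(C)=C/C)=C/CC/C(C)=C\CO | intermediate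
16 | ethyl (2Z,4S,6Z,10Z)-4,12-dihydroxy-10-methyl-6-[(tigloyloxy)methyl]-2-[(Bpin)methyl]dodeca-2,6,10-trienoate | CCOC(=O)/C(CB1OC(C)(C)C(C)(C)O1)=C\[C@@H](O)C/C(COC(=O)/C(C)=C/C)=C/CC/C(C)=C\CO | intermediate
17 | (2Z,6Z)-8-hydroxy-6-methyl-2-({(2S)-5-oxo-4-[(Bpin)methyl]-2,5-dihydrofuran-2-yl}methyl)octa-2,6-dien-1-yl tiglate | O=C1O[C@@H](C/C(COC(=O)/C(C)=C/C)=C/CC/C(C)=C\CO)C=C1CB1OC(C)(C)C(C)(C)O1 | intermediate
18 | (2Z,6Z)-6-methyl-8-oxo-2-({(2S)-5-oxo-4-[(Bpin)methyl]-2,5-dihydrofuran-2-yl}methyl)octa-2,6-dien-1-yl tiglate | O=C1O[C@@H](C/C(COC(=O)/C(C)=C/C)=C/CC/C(C)=C\C=O)C=C1CB1OC(C)(C)C(C)(C)O1 | intermediate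
19 | 6-O-(Bpin) borate of 20 | C=C1C(=O)O[C@H]2C/C(COC(=O)/C(C)=C/C)=C/CC/C(C)=C\[C@@H](OB3OC(C)(C)C(C)(C)O3)[C@H]12 | intermediate
20 | (1(10)Z,4Z,6R,7S,8S)-6-hydroxy-14-(tigloyloxy)germacra-1(10),4,11(13)-trien-12,8-olide (C2 and C9 trans across C1=C10; C3 and C6 cis across C4=C5; trans-fused lactone) | C=C1C(=O)O[C@H]2C/C(COC(=O)/C(C)=C/C)=C/CC/C(C)=C\[C@@H](O)[C@H]12 | intermediate
21 | CNP0116446.1, (1(10)Z,4S,5R,6S,7S,8S)-4,5-epoxy-6-hydroxy-14-(tigloyloxy)germacra-1(10),11(13)-dien-12,8-olide | C=C1C(=O)O[C@H]2C/C(COC(=O)/C(C)=C/C)=C/CC[C@]3(C)O[C@@H]3[C@@H](O)[C@H]12 | target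

**Step count and risks**
Total step count: 11. Longest linear sequence: 9 (steps 1, 2, 4, 5, 7, 8, 9, 10, 11).

The three steps most likely to fail:

Step 10 (the new macrocyclising allylboration). The risks are oligomerisation, protodeboronation of the allylboronate by the acid, and the wrong ring fusion. The fallback uses known chemistry, sets out from 17 and comes back at 20. Silylation of the C6 alcohol (TBSCl, imidazole, CH2Cl2) gives the silyl ether F1. Oxidation of the carbon–boron bond (NaBO3·4H2O, THF/pH 7 buffer, 0 °C) gives the 3-(hydroxymethyl)butenolide F2. Appel bromination (CBr4, PPh3) gives the allylic bromide F3. Desilylation (PPTS, MeOH) gives the bromo alcohol F4, and MnO2 gives the bromo enal F5. An intramolecular Nozaki–Hiyama-type Barbier allylation (CrCl2, THF, high dilution, rt) then gives 20 through the same chair-type addition; this is the established way of closing ten-membered α-methylene lactone carbocycles from bromomethyl enoate aldehydes.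

Step 7 (one-pot aminoxylation and Z-olefination). The risks are that the borylated phosphonate 13 is an untested reagent whose anion may be sluggish, that the boronate may not survive, and that nitrosobenzene over-reacts with the limiting aldehyde. The fallback sets out from 11 and comes back at 17. The same (R)-proline/nitrosobenzene aminoxylation gives 14, which is olefinated in the same pot with commercial 12 (NaI, DBU) to the boron-free Z enoate F6. Zn/AcOH cleaves the N–O bond to the hydroxy enoate F7, which lactonises to the 3-unsubstituted butenolide F8. α-Iodination (I2, pyridine, CH2Cl2) gives the iodobutenolide F9. Negishi coupling (Pd(PPh3)4, THF) with the borylmethylzinc iodide F10, made from the iodomethyl boronate and zinc dust, gives 17.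

Step 4 (B-alkyl Suzuki coupling). The risks are that the allylic tiglate ionises on zerovalent palladium or is hydrolysed by the aqueous base, and that the free hydroxyl consumes borane. The fallback sets out from 8 and 5 and comes back at 11. Silylation of 8 (TBSCl, imidazole) gives the dienyl silyl ether F11. 9-BBN gives the alkylborane F12, which is coupled with the unesterified iodide 5 (PdCl2(dppf), AsPh3, Cs2CO3) to the mono-alcohol F13. Steglich esterification with tiglic acid gives the silyl-protected tiglate F14. PPTS in wet acetone then removes the acetal and the silyl ether together to give 11.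

**Further compounds**
F1 | step 10 | (2Z,6Z)-8-[(tert-butyldimethylsilyl)oxy]-6-methyl-2-({(2S)-5-oxo-4-[(Bpin)methyl]-2,5-dihydrofuran-2-yl}methyl)octa-2,6-dien-1-yl tiglate | O=C1O[C@@H](C/C(COC(=O)/C(C)=C/C)=C/CC/C(C)=C\CO[Si](C)(C)C(C)(C)C)C=C1CB1OC(C)(C)C(C)(C)O1
F2 | step 10 | (2Z,6Z)-8-[(tert-butyldimethylsilyl)oxy]-2-{[(2S)-4-(hydroxymethyl)-5-oxo-2,5-dihydrofuran-2-yl]methyl}-6-methylocta-2,6-dien-1-yl tiglate | O=C1O[C@@H](C/C(COC(=O)/C(C)=C/C)=C/CC/C(C)=C\CO[Si](C)(C)C(C)(C)C)C=C1CO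
F3 | step 10 | (2Z,6Z)-2-{[(2S)-4-(bromomethyl)-5-oxo-2,5-dihydrofuran-2-yl]methyl}-8-[(tert-butyldimethylsilyl)oxy]-6-methylocta-2,6-dien-1-yl tiglate | O=C1O[C@@H](C/C(COC(=O)/C(C)=C/C)=C/CC/C(C)=C\CO[Si](C)(C)C(C)(C)C)C=C1CBr
F4 | step 10 | (2Z,6Z)-2-{[(2S)-4-(bromomethyl)-5-oxo-2,5-dihydrofuran-2-yl]methyl}-8-hydroxy-6-methylocta-2,6-dien-1-yl tiglate | O=C1O[C@@H](C/C(COC(=O)/C(C)=C/C)=C/CC/C(C)=C\CO)C=C1CBr
F5 | step 10 | (2Z,6Z)-2-{[(2S)-4-(bromomethyl)-5-oxo-2,5-dihydrofuran-2-yl]methyl}-6-methyl-8-oxoocta-2,6-dien-1-yl tiglate | O=C1O[C@@H](C/C(COC(=O)/C(C)=C/C)=C/CC/C(C)=C\C=O)C=C1CBr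
F6 | step 7 | ethyl (2Z,4S,6Z,10Z)-4-(anilinooxy)-12-hydroxy-10-methyl-6-[(tigloyloxy)methyl]dodeca-2,6,10-trienoate | CCOC(=O)/C=C\[C@@H](ONc1ccccc1)C/C(COC(=O)/C(C)=C/C)=C/CC/C(C)=C\CO
F7 | step 7 | ethyl (2Z,4S,6Z,10Z)-4,12-dihydroxy-10-methyl-6-[(tigloyloxy)methyl]dodeca-2,6,10-trienoate | CCOC(=O)/C=C\[C@@H](O)C/C(COC(=O)/C(C)=C/C)=C/CC/C(C)=C\CO
F8 | step 7 | (2Z,6Z)-8-hydroxy-6-methyl-2-{[(2S)-5-oxo-2,5-dihydrofuran-2-yl]methyl}octa-2,6-dien-1-yl tiglate | O=C1O[C@@H](C/C(COC(=O)/C(C)=C/C)=C/CC/C(C)=C\CO)C=C1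
F9 | step 7 | (2Z,6Z)-8-hydroxy-2-{[(2S)-4-iodo-5-oxo-2,5-dihydrofuran-2-yl]methyl}-6-methylocta-2,6-dien-1-yl tiglate | O=C1O[C@@H](C/C(COC(=O)/C(C)=C/C)=C/CC/C(C)=C\CO)C=C1I
F10 | step 7 | iodo[(4,4,5,5-tetramethyl-1,3,2-dioxaborolan-2-yl)methyl]zinc | I[Zn]CB1OC(C)(C)C(C)(C)O1
F11 | step 4 | tert-butyldimethyl{[(2Z)-3-methylpenta-2,4-dien-1-yl]oxy}silane | C=C/C(C)=C\CO[Si](C)(C)C(C)(C)C
F12 | step 4 | 9-[(3Z)-5-[(tert-butyldimethylsilyl)oxy]-3-methylpent-3-en-1-yl]-9-borabicyclo[3.3.1]nonane | C(CB1C2CCCC1CCC2)/C(C)=C\CO[Si](C)(C)C(C)(C)C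
F13 | step 4 | (2Z,6Z)-8-[(tert-butyldimethylsilyl)oxy]-2-[2-(1,3-dioxolan-2-yl)ethyl]-6-methylocta-2,6-dien-1-ol | CC(C)(C)[Si](C)(C)OC/C=C(C)\CC/C=C(/CCC1OCCO1)CO
F14 | step 4 | (2Z,6Z)-8-[(tert-butyldimethylsilyl)oxy]-2-[2-(1,3-dioxolan-2-yl)ethyl]-6-methylocta-2,6-dien-1-yl tiglate | CC(C)(C)[Si](C)(C)OC/C=C(C)\CC/C=C(/CCC1OCCO1)COC(=O)/C(C)=C/C
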